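Free monomer that has become quenched substrate cannot return to a chain.

    free monomer + initiator → living end + monomer in chains (k1 = 5.2 × 10⁻⁵ /M/min)
    free monomer + living end → monomer in chains + living end, rate k2*[living end]*[free monomer] (k2 = 0.018 /M/min)
    initiator + stray impurity → spent initiator (k3 = 6.4 /M/min)
    protic impurity + free monomer → quenched substrate (k4 = 0.0076 /M/min)
    monomer in chains → over-reaction product (k5 = 4.1 × 10⁻⁷ /min)

| setting | north | west |
|---|---|---|
| free monomer | 2.6 M | 0.60 M |
| protic impurity | 0.520 M | 0.520 M |
| initiator | 1 mol% | 1 mol% |
| stray impurity | 2.9 mM | 2.9 mM |
| time | 5.0 d | 5.0 d |

- the average divides the monomer in chains by the number of chains begun, living and dead together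
- run time (north): 5.0 d

- which of the two ends with the longer chains by the average number of monomer units in a chain (chains begun, living or dead) ("neither" if they lie within 10%) (north / west / neither)
- average number of monomer units in a chain (chains begun, living or dead) at the end, north
- average number of monomer units in a chain (chains begun, living or dead) at the end, west

**The fork.** I followed one free monomer molecule, which may meet initiator, a living end or protic impurity. Between the first two, with initiator and living end at equal amounts, the odds go by the fork ratio, the growth constant over the starting constant, 346. Both routes feed on the same free monomer, so its level drops out of those odds. The length then depends on the exposure x, which is free monomer summed over time, multiplied by the starting constant: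

length = 1 + fork ratio × (x − 1 + e^(−x)) / (1 − e^(−x))

The amount of initiator cancels from this.

**The surplus.** Protic impurity is the limiting reagent of the quench in both flasks. It takes free monomer one for one, so its charge, once reacted, leaves a surplus of 0.0800 M in west and 2.08 M in north.

**Two ways.** For west, I first held the surplus over the whole 5.0 d, which gave x = 0.0300 and 6.21 units. Next I integrated the quench too, which added 0.0138 to x. That made x = 0.0437 and 8.63 units. The two ways part, and the first one cheats: west starts at 0.60 M, not at its surplus, and the stretch before the quench is through counts as exposure. I committed to 8.63 for west.

**North's estimate.** The same sum for north gave x = 0.780 and 153 units. I took that as a high estimate: the sum holds north's surplus whole, while chains take free monomer from it too, and my reckoning stopped there.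

**The forecast.** It said “North runs much longer than west.” It chose north, with 113 units for north (109 to 117) and 8.7 for west (8.3 to 9.1). My west figure differs slightly, and my high estimate for north stood well above its figure, at 153 units.

**The result.** The flasks gave north, with 113 units in north and 8.72 in west. With all amounts held and the time at 4.26 d or 5.91 d, north's length lay outside the forecast's range. West's chains are short mainly because of its lower free monomer charge: given north's charge, west reached 113. North's 0.0103 M of living end is a share 0.447 of the initiator the stray impurity spared, and through the fork ratio that share gives 114 units. The neighbour, west with 0.31 M of protic impurity, has a surplus of 0.290 M, so x = 0.114 and the rule gives 21.1 units; that flask reached 21.0.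

(The constants used here were drawn at random within sensible limits; the result is computed.)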